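From 10.0 min on, the autumn flask stands still within its scatter, so the clock here is short against the 30.0 min of a dosed run.

| flask | substrate | coupling partner | remark | time |
|---|---|---|---|---|
| autumn | 0.25 M | 1.5 equiv | run made earlier |  |
| summer | 0.12 M | 1.5 equiv | run made earlier |  |
| south | 0.25 M | 1.50 equiv | everything together in a closed stirred flask, run for 30 min | 30 min |
| north-east | 0.25 M | 1.50 equiv (fed, over 30.0 min) | all but coupling partner at the start; coupling partner goes in evenly over 30.0 min, the run ends at 30 min | 30 min |
| north | 0.25 M (fed, over 30.0 min) | 1.50 equiv | all but substrate at the start; substrate goes in evenly over 30.0 min, the run ends at 30 min | 30 min |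
| north-west | 0.25 M | 1.50 equiv | a single well-mixed tank run continuously and read at steady state, 30 min in it on average |  |

| run | time / min | target / % | side product A / % | side product B / % |
|---|---|---|---|---|
| autumn | 3.00 | 17.4 | 0.1 | 50.8 |
| autumn | 6.00 | 18.6 | 1.3 | 54.5 |
| autumn | 10.0 | 19.3 | 0.6 | 59.9 |
| autumn | 12.0 | 17.8 | 0.8 | 60.8 |
| autumn | 15.0 | 20.6 | 0 | 59.7 |
| autumn | 20.0 | 19.0 | 2.2 | 58.6 |
| summer | 0.200 | 3.4 | 1.8 | 7.3 |
| summer | 0.667 | 5.4 | 0.7 | 16.2 |
| summer | 1.00 | 9.8 | 0 | 21.9 |
| summer | 1.50 | 10.4 | 2.5 | 28.7 |
| summer | 2.50 | 12.5 | 3.1 | 37.0 |
| summer | 3.00 | 14.6 | 1.8 | 41.1 |

(readings scatter by 1 percentage point)

- in percentages every species weighs as the substrate in it: one side product B or side product C counts as two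
- the stated concentrations are those of everything mixed, before any reaction; amounts are the same in each set-up
- on the list of suspects stand: substrate -> side product A; substrate + target -> side product C; 2 coupling partner -> self-condensation product; substrate + coupling partner -> target; target <-> isomer of the product; 2 substrate -> side product B
- the feed brings no volume worth counting
- the earlier runs were made in a closed, stirred flask

1. the set-up with the highest share of target in all that became target or side product A or side product B or isomer of the product or side product C, at the outlet or at the end ("none" if the first two lie within 2 percentage points) (south / north-east / north / north-west / none)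
2. share of target in all that became target or side product A or side product B or isomer of the product or side product C, at the outlet or at the end, south
3. share of target in all that became target or side product A or side product B or isomer of the product or side product C, at the outlet or at the end, north-east
4. share of target in all that became target or side product A or side product B or isomer of the product or side product C, at the outlet or at the end, north
5. share of target in all that became target or side product A or side product B or isomer of the product or side product C, at the outlet or at the end, north-west

Both chemists read the same number: λ, the base-ten logarithm of side product B over target, a log selectivity factor. At 3.00 min the autumn run gives 0.465 and the summer run 0.449. The charge differs by 0.319 in logs and λ by 0.0160, far less, so concentration cancels and both steps look second order. Then the ratio of the two rates should follow substrate over partner, one for one, and λ, which counts the amounts accumulated so far, should sink after it.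

But at 3.00 min in the autumn run, at most 31.8% of the substrate is left, a fall of 0.498 in logs. Coupling has cost the partner little, just 17.4% of the substrate charge against 1.5 equiv. Yet λ at 20.0 min is still 0.489. Why does it not fall?

The first chemist, who made the forecast, says substrate eats target: “The target stays flat while substrate remains”. Slow substrate then trades side product B for side product C at the same cap, so the forecast reads south 19.5%, north-east 7.5%, north 18%, north-west 13%, best: none.

The second chemist, and this reckoning is my own, says the partner is leaving by itself, through self-condensation. Then substrate over partner sinks by less than substrate does, and λ need not sink after it. A dose stretched 0.477 in logs beyond the autumn clock meets a partner that has been condensing with itself from the start, so I expect north well under south, with λ there above 0.465.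

The simulation gives south 18.4%, north-east 7.93%, north 8.19%, north-west 14.0%; best: south.

    substrate → side product A (k = 1.10 × 10⁻⁴ s⁻¹)
    substrate + target → side product C (k = 0.0130 M⁻¹ s⁻¹)
    2 coupling partner → self-condensation product (k = 0.0130 M⁻¹ s⁻¹)
    substrate + coupling partner → target (k = 0.0120 M⁻¹ s⁻¹)
    target ⇌ isomer of the product (K = 0.110, k = 0.00560 s⁻¹)
    2 substrate → side product B (k = 0.0230 M⁻¹ s⁻¹)

North ends at λ = 0.950, above 0.465, with partner at 3.09% of its charge and substrate at 19.9%. The first chemist keeps south, where side product C reaches 16.4% and λ ends at 0.523. The neighbouring flask is south with 0.380 equiv of partner. Cutting the partner adds 0.596, so λ should be 1.06. That flask ends with side product B at 78.5% and target at 7.68%, which is λ = 1.01.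

(All runs come from a simulation for substances that don't exist; the scatter is artificial.)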